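Retrosynthetic cuts, in order: the O6 benzoate and the C6–H bond (back to a C6 ketone), the C4=C5 alkene (back to a C4 oxygen β to that ketone), the C1–O and C2–O bonds together (back to a C1=C2 enone), and last C1–C7 (back to formaldehyde).
Enabling feature: on the cyclohexene ring, O1 (on the tertiary carbinol carbon C1 that carries C7H2OBz) and O2 (on the acetate carbon C2) are cis to each other and trans to O3 (on the benzoate carbon C3). One suprafacial oxidation of C1=C2 anti to an existing C3 oxygen therefore fixes both centres.
Forward order: the carbocycle is never built, because it is the ring of (−)-quinic acid. It is degraded to a C3/C4-acetonide enone, extended by C7 at C1, oxidised across C1=C2, unsaturated at C4=C5 and finally reduced at C6.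
Stereochemistry: C3 is quinic C4 (chiral pool), and quinic C3 (= C4) serves as a temporary control element and later as a leaving group. C1 and C2 come from osmylation anti to the acetonide, and C6 from hydride delivery by the C1 hydroxyl.

Key step: step 7

Numbering and faces (used for every compound): C1 = tertiary carbinol carbon, C7 = its CH2O arm, C2 = acetate carbon, C3 and C6 = benzoate carbons, C4=C5 = alkene. Quinic acid carbons 1 to 6 become C6, C5, C4, C3, C2 and C1. With the ring drawn flat and C1 to C6 running clockwise, β is toward the viewer and α away. The target has O1 and O2 β, and O3, O6 and C7 α.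

Step 1
Reactants: 1 (−)-quinic acid
Product: 2 quinide acetonide (γ-lactone from the β carboxyl on C6 to the β oxygen O2; isopropylidene on the cis α oxygens O3/O4; free α hydroxyl on C6)
Conditions: 2,2-dimethoxypropane, p-TsOH (cat.), acetone, reflux
Reagents that add atoms: 2,2-dimethoxypropane, COC(C)(C)OC
Why: Acid-catalysed transketalisation selects the only cis-vicinal diol (O3/O4) while the carboxyl, which is cis to O2, closes the bridged γ-lactone, so acetonide formation with lactonisation carries all stereocentres over untouched.

Step 2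
Reactants: 2 quinide acetonide
Product: 3 triol acetonide (C6 bears α OH and β CH2OH; C2–OH β; O3/O4 acetonide α)
Conditions: NaBH4, EtOH, 0 °C to rt
Reagents that add atoms: none
Why: The strained, α-oxygenated lactone is electrophilic enough for borohydride reduction down to the primary alcohol, which changes no stereocentre and exposes the C6(OH)–CH2OH glycol.

Step 3
Reactants: 3 triol acetonide
Product: 4 β-hydroxy ketone (C6 ketone; C2–OH β; O3/O4 acetonide α)
Conditions: NaIO4, pH 7 phosphate buffer, 0 °C to rt
Reagents that add atoms: none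
Why: Periodate cleaves the only free vicinal diol (Malaprade glycol cleavage), turning C6 into the ketone while the isolated C2 hydroxyl and the acetonide are inert.

Step 4
Reactants: 4 β-hydroxy ketone
Product: 6 (4S,5R)-4,5-(isopropylidenedioxy)cyclohex-2-en-1-one (C6 ketone; C1=C2; O3/O4 acetonide α), via C2 mesylate 5 (not isolated)
Conditions: MsCl, Et3N, CH2Cl2, 0 °C
Reagents that add atoms: none
Why: Mesylation places a far better leaving group β to the ketone than the acetonide oxygen at C4, so triethylamine expels it by E1cB elimination through the C1 enolate and leaves C3 and C4 intact.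

Step 5
Reactants: 6 enone acetonide; 7 formaldehyde
Product: 8 2-(hydroxymethyl) enone (6 with C7H2OH on C1)
Conditions: 37% aq. CH2O, DMAP (cat.), THF/H2O, rt
Reagents that add atoms: formaldehyde (7), C=O
Why: In the Morita–Baylis–Hillman reaction DMAP adds reversibly to C2, the C1 enolate captures formaldehyde and loss of DMAP restores the enone, which forms C1–C7 under conditions mild enough to spare the base-labile C4–O bond.

Step 6
Reactants: 8 2-(hydroxymethyl) enone; 9 benzoyl chloride
Product: 10 [(3S,4R)-3,4-(isopropylidenedioxy)-6-oxocyclohex-1-en-1-yl]methyl benzoate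
Conditions: BzCl, pyridine, CH2Cl2, 0 °C
Reagents that add atoms: benzoyl chloride (9), O=C(Cl)c1ccccc1
Why: O-acylation of the unhindered primary allylic alcohol with an acid chloride is fast at 0 °C, and pyridine is too weak a nucleophile to displace the allylic benzoate it creates.

Step 7
Reactants: 10 benzoyloxymethyl enone acetonide
Product: 12 C1,C2-diol ketone (O1/O2 β; O3/O4 acetonide α; C7H2OBz α on C1; C6 ketone), via cyclic osmate ester 11 (not isolated)
Conditions: OsO4 (cat.), NMO, citric acid, t-BuOH/H2O, rt
Reagents that add atoms: osmium tetroxide, O=[Os](=O)(=O)=O; N-methylmorpholine N-oxide, C[N+]1([O-])CCOCC1; water, O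
Why: OsO4 (octavalent osmium) adds to C1=C2 in a concerted suprafacial [3+2] cycloaddition to give the hexavalent osmium glycolate 11, which NMO reoxidises and water hydrolyses, so the C1–O and C2–O bonds are made and the metal is returned. The closest known reaction type is the catalytic syn-dihydroxylation of 4-alkoxycyclohex-2-enones with OsO4/NMO, run here in the citric acid variant used for electron-poor alkenes, which also protonates the N-methylmorpholine that could otherwise displace or shift the allylic benzoate or expel the C4 oxygen. No ring of the product is closed, since only the transient five-membered dioxaosmolane ring of 11 forms and opens again. C2 is set by attack anti to the allylic C3–O bond, and C1 follows from C2 because both oxygens leave one osmium atom on one face. The selectivity needed is facial, and it is secured by the cis-fused dioxolane ring, which covers the α face at C3 and C4 and leaves only the convex β face open. Chemoselectivity is not at stake because C1=C2 is the only alkene.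

Step 8
Reactants: 12 C1,C2-diol ketone; 13 acetic anhydride
Product: 14 C2 acetate (12 with O2 acetylated; C1–OH free)
Conditions: Ac2O, pyridine, CH2Cl2, 0 °C to rt
Reagents that add atoms: acetic anhydride (13), CC(=O)OC(C)=O
Why: Kinetically selective O-acetylation distinguishes the secondary C2 hydroxyl, the only one in the molecule at this stage, from the hindered tertiary C1 hydroxyl.

Step 9
Reactants: 14 C2 acetate
Product: 15 C3,C4-diol (O3 and O4 free and α; O2 acetate β; C1–OH β; C7 benzoate; C6 ketone)
Conditions: TFA, H2O, CH2Cl2, 0 °C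
Reagents that add atoms: none
Why: Acid-catalysed hydrolysis cleaves the dioxolane ketal while the esters survive, and acyl shifts, which are base-promoted, stay slow at low pH and low temperature.

Step 10
Reactants: 15 C3,C4-diol; 9 benzoyl chloride
Product: 17 C4=C5 enone (C6 ketone; O3 benzoate α; O2 acetate β; C1–OH β; C7 benzoate), via 3,4-dibenzoate 16 (not isolated)
Conditions: BzCl, pyridine, CH2Cl2, 0 °C to rt; then Et3N, 0 °C
Reagents that add atoms: benzoyl chloride (9), O=C(Cl)c1ccccc1
Why: Both secondary hydroxyls are benzoylated, and because C5 holds the only enolisable hydrogens and the C4 benzoate lies β to the ketone, triethylamine expels just that benzoate by E1cB elimination while C3 keeps its ester and its configuration.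

Step 11
Reactants: 17 C4=C5 enone
Product: 18 C6 allylic alcohol (O6 α, trans to O1; otherwise as 17)
Conditions: Me4NBH(OAc)3, MeCN/AcOH, −20 °C
Reagents that add atoms: none
Why: In the hydroxyl-directed triacetoxyborohydride (Saksena–Evans) reduction the reagent, inert toward the enone by itself, exchanges one acetate for the β C1 hydroxyl and then passes its hydride to the β face of the neighbouring C6 carbonyl carbon, so 1,2-reduction places O6 on the α face.

Step 12
Reactants: 18 C6 allylic alcohol; 9 benzoyl chloride
Product: 19 target, [(1R,2S,5R,6S)-6-acetoxy-2,5-bis(benzoyloxy)-1-hydroxycyclohex-3-en-1-yl]methyl benzoate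
Conditions: BzCl, pyridine, DMAP (cat.), CH2Cl2, 0 °C
Reagents that add atoms: benzoyl chloride (9), O=C(Cl)c1ccccc1
Why: Selective O-acylation benzoylates the secondary allylic C6 hydroxyl much faster than the hindered tertiary C1 hydroxyl, and a prior benzoyl shift between O7 and O6 would be harmless because both positions end as benzoates.

Compound list
1 | (−)-quinic acid, (1S,3R,4S,5R)-1,3,4,5-tetrahydroxycyclohexane-1-carboxylic acid | OC(=O)[C@]1(O)C[C@@H](O)[C@@H](O)[C@H](O)C1 | starting material
2 | quinide acetonide (lactone C6-carboxyl to O2, O3/O4 isopropylidene) | O[C@@]1(C2=O)C[C@H]3OC(C)(C)O[C@H]3[C@H](O2)C1 | intermediate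
3 | triol acetonide (C6 OH and CH2OH, C2–OH β, O3/O4 acetonide α) | O[C@@]1(CO)C[C@H]2OC(C)(C)O[C@H]2[C@H](O)C1 | intermediate
4 | β-hydroxy ketone (C6 ketone, C2–OH β, O3/O4 acetonide α) | O=C1C[C@H]2OC(C)(C)O[C@H]2[C@H](O)C1 | intermediate
5 | C2 mesylate of 4 | O=C1C[C@H]2OC(C)(C)O[C@H]2[C@H](OS(C)(=O)=O)C1 | intermediate
6 | (4S,5R)-4,5-(isopropylidenedioxy)cyclohex-2-en-1-one | O=C1C[C@H]2OC(C)(C)O[C@H]2C=C1 | intermediate
7 | formaldehyde | C=O | starting material
8 | 2-(hydroxymethyl) enone acetonide | O=C1C[C@H]2OC(C)(C)O[C@H]2C=C1CO | intermediate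
9 | benzoyl chloride | O=C(Cl)c1ccccc1 | starting material
10 | [(3S,4R)-3,4-(isopropylidenedioxy)-6-oxocyclohex-1-en-1-yl]methyl benzoate | O=C1C[C@H]2OC(C)(C)O[C@H]2C=C1COC(=O)c1ccccc1 | intermediate
11 | cyclic osmate ester (dioxo hexavalent osmium glycolate on β O1/O2) | O=C1C[C@H]2OC(C)(C)O[C@H]2[C@@H]3O[Os](=O)(=O)O[C@]13COC(=O)c1ccccc1 | intermediate
12 | C1,C2-diol ketone (O1/O2 β, O3/O4 acetonide α, C7 benzoate) | O=C1C[C@H]2OC(C)(C)O[C@H]2[C@H](O)[C@@]1(O)COC(=O)c1ccccc1 | intermediate
13 | acetic anhydride | CC(=O)OC(C)=O | starting material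
14 | C2 acetate of 12 | O=C1C[C@H]2OC(C)(C)O[C@H]2[C@H](OC(C)=O)[C@@]1(O)COC(=O)c1ccccc1 | intermediate
15 | C3,C4-diol (O2 acetate, C7 benzoate, C6 ketone) | O=C1C[C@@H](O)[C@@H](O)[C@H](OC(C)=O)[C@@]1(O)COC(=O)c1ccccc1 | intermediate
16 | 3,4-dibenzoate of 15 | O=C1C[C@@H](OC(=O)c2ccccc2)[C@@H](OC(=O)c2ccccc2)[C@H](OC(C)=O)[C@@]1(O)COC(=O)c1ccccc1 | intermediate
17 | C4=C5 enone (O3 benzoate α, O2 acetate β, C1–OH β, C7 benzoate) | O=C1C=C[C@@H](OC(=O)c2ccccc2)[C@H](OC(C)=O)[C@@]1(O)COC(=O)c1ccccc1 | intermediate
18 | C6 allylic alcohol (O6 α) | O[C@H]1C=C[C@@H](OC(=O)c2ccccc2)[C@H](OC(C)=O)[C@@]1(O)COC(=O)c1ccccc1 | intermediate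
19 | [(1R,2S,5R,6S)-6-acetoxy-2,5-bis(benzoyloxy)-1-hydroxycyclohex-3-en-1-yl]methyl benzoate | CC(=O)O[C@H]1[C@H](OC(=O)c2ccccc2)C=C[C@H](OC(=O)c2ccccc2)[C@]1(O)COC(=O)c1ccccc1 | target

Total step count: 12. Longest linear sequence: 12 steps (1 to 19).

Steps most likely to fail

Step 7. Osmylation of a trisubstituted alkene that is conjugated to a ketone and carries an allylic ester may be slow. Amine-induced displacement or migration of the benzoate, or β-elimination of the C4 oxygen, could then overtake it. The fallback sets out from 10 and returns at 14, and it takes the ketone out of conjugation for the oxidation. NaBH4/CeCl3·7H2O in MeOH (Luche reduction) should attack the convex β face and give the C6 allylic alcohol F1. TBSOTf/2,6-lutidine should convert it to the silyl ether F2, whose alkene is no longer electron-poor and is flanked by two α allylic oxygens (O3 and O6). OsO4/NMO should therefore give the β,β-diol F3. Ac2O/pyridine should give the C2 acetate F4 and HF·pyridine the C6 alcohol F5. IBX in DMSO, which oxidises glycols without C–C cleavage, should then give 14.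

Step 10. While O3 is free, the neighbouring acetyl group may migrate from O2 to O3 under the basic acylation conditions. The base may also go on to deprotonate the product enone at C3, with loss of the C2 acetate. The fallback sets out from 12 and returns at 17, and it introduces the acetate only after the C3 benzoate is in place. TBSOTf/2,6-lutidine should silylate the secondary hydroxyl of 12 to give the C2 silyl ether F6, and aqueous AcOH at 40 °C should remove the acetonide to give the C3,C4-diol F7. BzCl/pyridine should give the dibenzoate F8, which Et3N should convert to the silyloxy enone F9. HF·pyridine should free the C1,C2-diol enone F10, and Ac2O/pyridine should acetylate its only secondary hydroxyl to give 17.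

Step 11. Ligand exchange at the hindered tertiary hydroxyl may be slow, so that undirected hydride attack from the α face erodes the facial selectivity or reduction stalls. The fallback sets out from 17 and returns at 19, and it seeks the opposite face on purpose and corrects it by inversion. NaBH4/CeCl3·7H2O in MeOH at −78 °C should add hydride along the axial trajectory anti to the pseudoaxial C1–O bond. That is the α face, and attack there gives the C6-epimeric alcohol F11 (O6 β). A Mitsunobu reaction (PPh3, DIAD, benzoic acid, THF, 0 °C) should then install the benzoate with inversion at C6 and give 19 directly.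

Further compounds
F1 | step 7 | C6 allylic alcohol (O6 α) from 1,2-reduction of 10 | O[C@H]1C[C@H]2OC(C)(C)O[C@H]2C=C1COC(=O)c1ccccc1
F2 | step 7 | C6 tert-butyldimethylsilyl ether of F1 | CC(C)(C)[Si](C)(C)O[C@H]1C[C@H]2OC(C)(C)O[C@H]2C=C1COC(=O)c1ccccc1
F3 | step 7 | C1,C2-diol (O1/O2 β) of F2 | CC(C)(C)[Si](C)(C)O[C@H]1C[C@H]2OC(C)(C)O[C@H]2[C@H](O)[C@@]1(O)COC(=O)c1ccccc1
F4 | step 7 | C2 acetate of F3 | CC(C)(C)[Si](C)(C)O[C@H]1C[C@H]2OC(C)(C)O[C@H]2[C@H](OC(C)=O)[C@@]1(O)COC(=O)c1ccccc1
F5 | step 7 | C6 alcohol from desilylation of F4 | O[C@H]1C[C@H]2OC(C)(C)O[C@H]2[C@H](OC(C)=O)[C@@]1(O)COC(=O)c1ccccc1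
F6 | step 10 | C2 tert-butyldimethylsilyl ether of 12 | O=C1C[C@H]2OC(C)(C)O[C@H]2[C@H](O[Si](C)(C)C(C)(C)C)[C@@]1(O)COC(=O)c1ccccc1
F7 | step 10 | C3,C4-diol from F6 | O=C1C[C@@H](O)[C@@H](O)[C@H](O[Si](C)(C)C(C)(C)C)[C@@]1(O)COC(=O)c1ccccc1
F8 | step 10 | 3,4-dibenzoate of F7 | O=C1C[C@@H](OC(=O)c2ccccc2)[C@@H](OC(=O)c2ccccc2)[C@H](O[Si](C)(C)C(C)(C)C)[C@@]1(O)COC(=O)c1ccccc1
F9 | step 10 | C4=C5 enone with C2 silyl ether and C3 benzoate | O=C1C=C[C@@H](OC(=O)c2ccccc2)[C@H](O[Si](C)(C)C(C)(C)C)[C@@]1(O)COC(=O)c1ccccc1
F10 | step 10 | C1,C2-diol enone (O3 and O7 benzoates) | O=C1C=C[C@@H](OC(=O)c2ccccc2)[C@H](O)[C@@]1(O)COC(=O)c1ccccc1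
F11 | step 11 | C6 epimer of 18 (O6 β) | O[C@@H]1C=C[C@@H](OC(=O)c2ccccc2)[C@H](OC(C)=O)[C@@]1(O)COC(=O)c1ccccc1
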